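**Strategy.** Ring A (cyclopentane C1–C5: C1 quaternary methyl carbon, C2 acetoxy carbon, C4 isopropyl carbinol, C5 ring-fusion CH) is cut into methyl vinyl ketone (C3–C6) and a masked 3-methylbutenolide (C2, C1, C10, C9). One pot joins C2–C3 by a catalytic enantioselective aldol reaction and, after lactonisation, C1–C5 by an intramolecular Rauhut–Currier reaction, a formal [3+2] annulation. It exploits the cis relation of the C2 oxygen and the C1–C10–C9(=O) arm, a hidden γ-lactone. The precursor is an acyclic (Z)-formyl ester plus methyl vinyl ketone; the product, a cis-fused α-methylene keto lactone, steers the C4 and C5 stereocentres before the lactone becomes the C9 enone and ring B is closed by metathesis.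

Key step: step 2

Remark (numbering): C1 = methyl-bearing ring-fusion carbon, C2 = CH–OAc, C3 = CH2, C4 = C(OH)(i-Pr), C5 = ring-fusion CH, C6 = CH–O-aroyl, C7=C8(CH3), C9 = ketone, C10 = CH2; α = face of the C5 hydrogen, β = face of the C1 methyl group.

Assumption (chemistry): (S,S)-ProPhenol is taken to give the (R)-aldol at C2, by analogy with its sense of induction for other aldehydes; should the sense be opposite, the (R,R)-ligand is used.

**Step 1**
Reactants: 1 5-hydroxy-4-methylfuran-2(5H)-one
Product: 2 methyl (2Z)-3-methyl-4-oxobut-2-enoate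
Conditions: MeI, KHCO3, DMF, 0 °C → rt
Reagents that add atoms: iodomethane CI
Why: Alkylation of the carboxylate of the ring-opened (Z)-formyl acid tautomer of the pseudo-acid should give the open-chain ester, whose Z geometry is inherited from the butenolide ring (carboxylate O-alkylation; no stereocentre is formed).

**Step 2**
Reactants: 2 methyl (2Z)-3-methyl-4-oxobut-2-enoate; 3 but-3-en-2-one (methyl vinyl ketone)
Product: 6 (3aS,6aR)-3a-methyl-4-methylidenetetrahydro-2H-cyclopenta[b]furan-2,5(3H)-dione, via aldol adduct 4 (not isolated), via butenolide enone 5 (not isolated)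
Conditions: Et2Zn (20 mol %), (S,S)-ProPhenol (10 mol %), 4 Å MS, THF, 0 °C; excess 3 evaporated; then PMe3 (30 mol %), t-AmOH, rt → 40 °C
Reagents that add atoms: none
Why: The zinc–ProPhenol complex deprotonates the methyl group of 3 and delivers the zinc dienolate to the aldehyde of 2 (direct catalytic asymmetric aldol reaction of methyl vinyl ketone), forming C2–C3 and setting C2 (R) under catalyst control; the zinc alkoxide then acylates the cis ester (5-exo-trig) to give butenolide 5 and methanol. PMe3 adds to the unsubstituted β-carbon of the vinyl ketone and the zwitterionic enolate attacks C1, the β-carbon of the butenolide, in a 5-exo-trig Michael addition (intramolecular Rauhut–Currier reaction), forming C1–C5; proton transfer and loss of PMe3 restore the exocyclic methylene group. The closest known reactions are the zinc–ProPhenol aldol of methyl vinyl ketone with aldehydes and the phosphine-catalysed cycloisomerisation of tethered enone/enoate pairs to five-membered rings. C1 is set by the tether, because the chain attached at C2 can reach only the butenolide face on which it stands, so the quaternary carbon should form with the lactone cis-fused (C2–O and C1–CH2 cis, methyl cis to the C2 hydrogen). The step needs the phosphine to add to the vinyl ketone and not to the butenolide, which the unsubstituted versus fully substituted β-carbons secure. It also needs excess 3 to be removed before the phosphine is added, so that intermolecular dimerisation does not compete.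

**Step 3**
Reactants: 6 (3aS,6aR)-3a-methyl-4-methylidenetetrahydro-2H-cyclopenta[b]furan-2,5(3H)-dione
Product: 7 (3aS,5R,6aR)-5-hydroxy-3a-methyl-4-methylidene-5-(propan-2-yl)hexahydro-2H-cyclopenta[b]furan-2-one
Conditions: i-PrMgCl, CeCl3, THF, −78 °C; aq. NH4Cl
Reagents that add atoms: isopropylmagnesium chloride CC(C)[Mg]Cl
Why: Organocerium 1,2-addition to the enone carbonyl (low basicity suppresses enolisation towards C3 and conjugate addition) should occur on the convex face of the cis-fused 2-oxabicyclo[3.3.0]octane, anti to the lactone ring and with no sp3 substituent on C5 to oppose it, placing isopropyl β and the C4 hydroxyl α.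

**Step 4**
Reactants: 7 (3aS,5R,6aR)-5-hydroxy-3a-methyl-4-methylidene-5-(propan-2-yl)hexahydro-2H-cyclopenta[b]furan-2-one
Product: 9 (3aS,4S,5R,6aR)-5-hydroxy-3a-methyl-5-(propan-2-yl)-4-(prop-2-en-1-yl)hexahydro-2H-cyclopenta[b]furan-2-one, via alkylborane 8 (not isolated)
Conditions: 9-BBN, THF, 0 → 50 °C; then CH2=CHBr, Pd(dppf)Cl2 (5 mol %), AsPh3, Cs2CO3, DMF–H2O, rt
Reagents that add atoms: bromoethene C=CBr
Why: Hydroboration of the exocyclic methylene puts boron on C6 and hydrogen on C5 from the α-face, away from the β-isopropyl and β-methyl groups on the two neighbouring carbons (C5–H α), and B-alkyl Suzuki–Miyaura coupling with vinyl bromide turns the borane into the allyl group.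

**Step 5**
Reactants: 9 (3aS,4S,5R,6aR)-5-hydroxy-3a-methyl-5-(propan-2-yl)-4-(prop-2-en-1-yl)hexahydro-2H-cyclopenta[b]furan-2-one
Product: 11 1-[(1S,2R,4R,5S)-2,4-dihydroxy-1-methyl-4-(propan-2-yl)-5-(prop-2-en-1-yl)cyclopentyl]-3-methylbut-3-en-2-one, via lactol alkoxide 10 (not isolated)
Conditions: 2-propenyllithium (from 2-bromopropene, t-BuLi; 2.5 equiv), THF, −78 °C; aq. NH4Cl
Reagents that add atoms: 2-propenyllithium [Li]C(C)=C (made in the flask from 2-bromopropene CC(Br)=C and tert-butyllithium [Li]C(C)(C)C)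
Why: Addition of an alkenyllithium to a γ-lactone at −78 °C should stop at the lithium lactol alkoxide, which gives the isopropenyl ketone and the free C2 hydroxyl on work-up (acyl substitution); the first equivalent deprotonates the tertiary alcohol and no stereocentre is touched.

**Step 6**
Reactants: 11 1-[(1S,2R,4R,5S)-2,4-dihydroxy-1-methyl-4-(propan-2-yl)-5-(prop-2-en-1-yl)cyclopentyl]-3-methylbut-3-en-2-one
Product: 12 (1R,2S,3S,4R)-4-hydroxy-2-methyl-2-(3-methyl-2-oxobut-3-en-1-yl)-4-(propan-2-yl)-3-(prop-2-en-1-yl)cyclopentyl acetate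
Conditions: Ac2O, pyridine, DMAP (cat.), CH2Cl2, 0 °C → rt
Reagents that add atoms: acetic anhydride CC(=O)OC(C)=O
Why: DMAP-catalysed acetylation should take the secondary C2 alcohol only, because the tertiary C4 alcohol next to the isopropyl group is too hindered under these conditions.

**Step 7**
Reactants: 12 (1R,2S,3S,4R)-4-hydroxy-2-methyl-2-(3-methyl-2-oxobut-3-en-1-yl)-4-(propan-2-yl)-3-(prop-2-en-1-yl)cyclopentyl acetate
Product: 13 (1R,3R,3aS,8aS)-3-hydroxy-6,8a-dimethyl-7-oxo-3-(propan-2-yl)-1,2,3,3a,4,7,8,8a-octahydroazulen-1-yl acetate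
Conditions: second-generation Grubbs catalyst (5 mol %), CH2Cl2 (5 mM), 40 °C
Reagents that add atoms: none
Why: Ring-closing metathesis between the allyl group and the isopropenyl ketone should close ring B as the trisubstituted C7=C8 enone with loss of ethene; the trans ring fusion follows from the trans arrangement of the two side chains.

**Step 8**
Reactants: 13 (1R,3R,3aS,8aS)-3-hydroxy-6,8a-dimethyl-7-oxo-3-(propan-2-yl)-1,2,3,3a,4,7,8,8a-octahydroazulen-1-yl acetate
Product: 16 (1R,3R,3aR,4R,8aS)-3,4-dihydroxy-6,8a-dimethyl-7-oxo-3-(propan-2-yl)-1,2,3,3a,4,7,8,8a-octahydroazulen-1-yl acetate, via dienol silyl ether 14 (not isolated), via silyl ether 15 (not isolated)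
Conditions: TMSOTf, Et3N, CH2Cl2, 0 °C → rt; then mCPBA, NaHCO3, CH2Cl2, −20 °C; then 1 M HCl, THF, 0 °C
Reagents that add atoms: 3-chloroperbenzoic acid OOC(=O)c1cccc(Cl)c1
Why: Soft enolisation should give the extended dienol silyl ether by γ-deprotonation at C6 (as with steroidal enones), and the peracid should attack its terminal carbon C6 (vinylogous Rubottom oxidation) from the α-face, opposite the β-methyl on C1 and the β-isopropyl on C4, giving the 6α-alcohol after desilylation.

**Step 9**
Reactants: 16 (1R,3R,3aR,4R,8aS)-3,4-dihydroxy-6,8a-dimethyl-7-oxo-3-(propan-2-yl)-1,2,3,3a,4,7,8,8a-octahydroazulen-1-yl acetate; 17 4-(acetyloxy)benzoic acid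
Product: 18 (1R,3R,3aR,4R,8aS)-1-(acetyloxy)-3-hydroxy-6,8a-dimethyl-7-oxo-3-(propan-2-yl)-1,2,3,3a,4,7,8,8a-octahydroazulen-4-yl 4-(acetyloxy)benzoate
Conditions: DCC, DMAP, CH2Cl2, rt
Reagents that add atoms: none
Why: Steglich esterification should acylate the secondary allylic C6 alcohol with retention of configuration and leave the tertiary C4 alcohol free.

**Step 10**
Reactants: 18 (1R,3R,3aR,4R,8aS)-1-(acetyloxy)-3-hydroxy-6,8a-dimethyl-7-oxo-3-(propan-2-yl)-1,2,3,3a,4,7,8,8a-octahydroazulen-4-yl 4-(acetyloxy)benzoate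
Product: 19 (1R,3R,3aR,4R,8aS)-1-(acetyloxy)-3-hydroxy-6,8a-dimethyl-7-oxo-3-(propan-2-yl)-1,2,3,3a,4,7,8,8a-octahydroazulen-4-yl 4-hydroxybenzoate
Conditions: NH4OAc, MeOH–H2O (4:1), rt
Reagents that add atoms: none
Why: Ammonium acetate-mediated methanolysis should cleave only the phenyl acetate, which is far more electrophilic than the secondary alkyl acetate at C2 and the benzoate ester (chemoselective transesterification; neutral conditions avoid elimination of the C6 ester).

**Compound list**

1 | 5-hydroxy-4-methylfuran-2(5H)-one (pseudo-acid, racemic) | CC1=CC(=O)OC1O | starting material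
2 | methyl (2Z)-3-methyl-4-oxobut-2-enoate | O=C/C(C)=C\C(=O)OC | intermediate
3 | but-3-en-2-one (methyl vinyl ketone) | CC(=O)C=C | starting material
4 | methyl (2Z,4R)-4-hydroxy-3-methyl-6-oxoocta-2,7-dienoate (formed as its zinc alkoxide) | C/C(=C/C(=O)OC)[C@H](O)CC(=O)C=C | intermediate
5 | (5R)-4-methyl-5-(2-oxobut-3-en-1-yl)furan-2(5H)-one | CC1=CC(=O)O[C@@H]1CC(=O)C=C | intermediate
6 | (3aS,6aR)-3a-methyl-4-methylidenetetrahydro-2H-cyclopenta[b]furan-2,5(3H)-dione (cis-fused) | O=C1C[C@]2(C)[C@H](O1)CC(=O)C2=C | intermediate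
7 | (3aS,5R,6aR)-5-hydroxy-3a-methyl-4-methylidene-5-(propan-2-yl)hexahydro-2H-cyclopenta[b]furan-2-one | O=C1C[C@]2(C)[C@H](O1)C[C@@](O)(C(C)C)C2=C | intermediate
8 | (3aS,4S,5R,6aR)-4-[(9-borabicyclo[3.3.1]nonan-9-yl)methyl]-5-hydroxy-3a-methyl-5-(propan-2-yl)hexahydro-2H-cyclopenta[b]furan-2-one | O=C1C[C@]2(C)[C@H](O1)C[C@@](O)(C(C)C)[C@H]2CB3C4CCCC3CCC4 | intermediate
9 | (3aS,4S,5R,6aR)-5-hydroxy-3a-methyl-5-(propan-2-yl)-4-(prop-2-en-1-yl)hexahydro-2H-cyclopenta[b]furan-2-one | O=C1C[C@]2(C)[C@H](O1)C[C@@](O)(C(C)C)[C@H]2CC=C | intermediate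
10 | lactol of 9 carrying the prop-1-en-2-yl group on the former lactone carbon (formed as its lithium alkoxide, either configuration at that carbon) | C=C(C)C1(O)C[C@]2(C)[C@H](O1)C[C@@](O)(C(C)C)[C@H]2CC=C | intermediate
11 | 1-[(1S,2R,4R,5S)-2,4-dihydroxy-1-methyl-4-(propan-2-yl)-5-(prop-2-en-1-yl)cyclopentyl]-3-methylbut-3-en-2-one | O[C@@H]1C[C@@](O)(C(C)C)[C@@H](CC=C)[C@]1(C)CC(=O)C(C)=C | intermediate
12 | (1R,2S,3S,4R)-4-hydroxy-2-methyl-2-(3-methyl-2-oxobut-3-en-1-yl)-4-(propan-2-yl)-3-(prop-2-en-1-yl)cyclopentyl acetate | CC(=O)O[C@@H]1C[C@@](O)(C(C)C)[C@@H](CC=C)[C@]1(C)CC(=O)C(C)=C | intermediate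
13 | (1R,3R,3aS,8aS)-3-hydroxy-6,8a-dimethyl-7-oxo-3-(propan-2-yl)-1,2,3,3a,4,7,8,8a-octahydroazulen-1-yl acetate (trans-fused) | CC(=O)O[C@@H]1C[C@@](O)(C(C)C)[C@H]2CC=C(C)C(=O)C[C@]12C | intermediate
14 | extended dienol trimethylsilyl ether of 13 (C6=C7 and C8=C9–OSiMe3; C4–OSiMe3) | CC(=O)O[C@@H]1C[C@@](O[Si](C)(C)C)(C(C)C)[C@H]2C=CC(C)=C(O[Si](C)(C)C)C[C@]12C | intermediate
15 | C4 trimethylsilyl ether of 16 | CC(=O)O[C@@H]1C[C@@](O[Si](C)(C)C)(C(C)C)[C@H]2[C@H](O)C=C(C)C(=O)C[C@]12C | intermediate
16 | (1R,3R,3aR,4R,8aS)-3,4-dihydroxy-6,8a-dimethyl-7-oxo-3-(propan-2-yl)-1,2,3,3a,4,7,8,8a-octahydroazulen-1-yl acetate | CC(=O)O[C@@H]1C[C@@](O)(C(C)C)[C@H]2[C@H](O)C=C(C)C(=O)C[C@]12C | intermediate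
17 | 4-(acetyloxy)benzoic acid | CC(=O)Oc1ccc(cc1)C(=O)O | starting material
18 | (1R,3R,3aR,4R,8aS)-1-(acetyloxy)-3-hydroxy-6,8a-dimethyl-7-oxo-3-(propan-2-yl)-1,2,3,3a,4,7,8,8a-octahydroazulen-4-yl 4-(acetyloxy)benzoate | CC(=O)O[C@@H]1C[C@@](O)(C(C)C)[C@H]2[C@H](OC(=O)c3ccc(OC(C)=O)cc3)C=C(C)C(=O)C[C@]12C | intermediate
19 | (1R,3R,3aR,4R,8aS)-1-(acetyloxy)-3-hydroxy-6,8a-dimethyl-7-oxo-3-(propan-2-yl)-1,2,3,3a,4,7,8,8a-octahydroazulen-4-yl 4-hydroxybenzoate | CC(=O)O[C@@H]1C[C@@](O)(C(C)C)[C@H]2[C@H](OC(=O)c3ccc(O)cc3)C=C(C)C(=O)C[C@]12C | target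

**Totals.** Total step count: 10. Longest linear sequence: 10 steps (1 → 19).

**Steps most likely to fail**

Step 2. The zwitterionic enolate may fail to add to the fully substituted butenolide carbon (slow or reversible closure), so that the vinyl ketone oligomerises instead; γ-deprotonation of the butenolide could also erode enantiomeric purity. The fallback sets out from 2 and comes back at 6, and replaces the unstabilised enolate by a β-keto ester anion. Commercial tert-butyl acetoacetate is silylated (TMSCl, Et3N) to tert-butyl 3-(trimethylsilyloxy)but-2-enoate F1 and then (LiN(i-Pr)2, TMSCl, THF, −78 °C) to 1-tert-butoxy-1,3-bis(trimethylsilyloxy)buta-1,3-diene F2. Vinylogous Mukaiyama aldol addition of F2 to 2, catalysed by Ti(OiPr)4 and (R)-BINOL, gives the silylated aldol adduct F3. Bu4NF added to the same flask desilylates it, so that the butenolide keto ester F4 forms and its stabilised anion closes by 5-exo Michael addition to the bicyclic keto lactone tert-butyl ester F5; both bonds are again made in one flask. TFA removes the tert-butyl group, and the β-keto acid F6 is methylenated with decarboxylation (aqueous HCHO, Et2NH) to give 6.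

Step 8. Silylation may go through the C10 enol (cross-conjugated dienol ether, then oxidation at C10 or C8), or the peracid may approach C6 from the β-face. The fallback sets out from 12 and comes back at 16, and oxygenates C6 before ring closure by a different mechanism. Allylic hydroxylation of the terminal allyl group of 12 with SeO2 (cat.) and t-BuOOH in CH2Cl2 (ene reaction, then [2,3] shift) gives the C6 allylic alcohol F7, the 6R epimer being separated. Ring-closing metathesis of F7 with the second-generation Grubbs catalyst then gives 16.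

Step 5. The lactol alkoxide may collapse before the quench, leading to a second addition or to conjugate addition to the new enone; the organolithium may also enolise the lactone. The fallback sets out from 9 and comes back at 11. The lactone is opened with MeNH(OMe)·HCl and i-PrMgCl (THF, −20 °C) to the Weinreb amide F8, and isopropenylmagnesium bromide is added; its chelated tetrahedral adduct cannot react further and gives 11 on work-up.

**Further compounds**

F1 | step 2 | tert-butyl 3-(trimethylsilyloxy)but-2-enoate | CC(O[Si](C)(C)C)=CC(=O)OC(C)(C)C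
F2 | step 2 | 1-tert-butoxy-1,3-bis(trimethylsilyloxy)buta-1,3-diene | C=C(O[Si](C)(C)C)C=C(O[Si](C)(C)C)OC(C)(C)C
F3 | step 2 | 1-tert-butyl 8-methyl (5R,6Z)-6-methyl-3,5-bis(trimethylsilyloxy)octa-2,6-dienedioate (silylated aldol adduct) | C/C(=C/C(=O)OC)[C@H](O[Si](C)(C)C)CC(O[Si](C)(C)C)=CC(=O)OC(C)(C)C
F4 | step 2 | tert-butyl 4-[(2R)-3-methyl-5-oxo-2,5-dihydrofuran-2-yl]-3-oxobutanoate | CC1=CC(=O)O[C@@H]1CC(=O)CC(=O)OC(C)(C)C
F5 | step 2 | tert-butyl (3aS,6aR)-3a-methyl-2,5-dioxohexahydro-2H-cyclopenta[b]furan-4-carboxylate (exo ester drawn; C4 epimerisable) | O=C1C[C@]2(C)[C@H](O1)CC(=O)[C@H]2C(=O)OC(C)(C)C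
F6 | step 2 | (3aS,6aR)-3a-methyl-2,5-dioxohexahydro-2H-cyclopenta[b]furan-4-carboxylic acid | O=C1C[C@]2(C)[C@H](O1)CC(=O)[C@H]2C(=O)O
F7 | step 8 | (1R,2S,3R,4R)-4-hydroxy-3-[(1R)-1-hydroxyprop-2-en-1-yl]-2-methyl-2-(3-methyl-2-oxobut-3-en-1-yl)-4-(propan-2-yl)cyclopentyl acetate | CC(=O)O[C@@H]1C[C@@](O)(C(C)C)[C@@H]([C@H](O)C=C)[C@]1(C)CC(=O)C(C)=C
F8 | step 5 | 2-[(1S,2R,4R,5S)-2,4-dihydroxy-1-methyl-4-(propan-2-yl)-5-(prop-2-en-1-yl)cyclopentyl]-N-methoxy-N-methylacetamide | O[C@@H]1C[C@@](O)(C(C)C)[C@@H](CC=C)[C@]1(C)CC(=O)N(C)OC
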